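**Retrosynthetic overview**
1. Locants: oxolanone ring O1, C2 (quaternary), C3H2, C4H2, C5(=O); C1' is the side-chain CH(CO2H). The last disconnection is the primary alkyl ester C–O bond. It is made by opening O-trifluoroacetyl-D-malic anhydride at its C1 carbonyl with the ω-hydroxy lactone diacid, and D-malic acid brings the remote stereocentre.
2. Enabling feature: lactone carbonyl C5 and the carboxyl carbon on C1' are the two ends of the six-carbon path C5–C4–C3–C2–C1'–CO2H. This 1,6-dicarboxyl pair reconnects to the C=C of a cyclohexene. C2 carries both an oxygen and a carboxyl carbon, so it maps onto the substituted carbon of a captodative 2-acyloxyacrolein.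
3. Key disconnection: retro-Diels–Alder of that cyclohexene to an (E)-1-alkylbuta-1,3-diene and 2-acetoxyacrolein. The forward step forms C3–C4 and the hindered C2–C1' bond together and sets both core stereocentres from two achiral partners.
4. Ring order: temporary cyclohexene (step 7), then its oxidative cleavage to a triacid (step 8), then the oxolanone ring by lactonisation (step 9).
5. The diene comes from alkylation of 3-sulfolene and SO2 extrusion. The dienophile comes from a retro-hetero-Diels–Alder reaction of a 4H-1,3-dioxin.

Key step: step 7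

Assumption: the sense of induction in step 7 is assigned from the formyl C–H···O pre-transition-state model of oxazaborolidinium–enal complexes, which calls for the (R)-prolinol-derived catalyst to reach the (1S,2S) adduct. Both catalyst antipodes are commercial, so the antipode would be exchanged if the sense proved opposite.

**Route**

Step 1
Reactants: 1 10-bromodecan-1-ol
Product: 2 (10-bromodecyloxy)triisopropylsilane
Conditions: TIPSCl, imidazole, CH2Cl2, 0 °C to rt
Reagents that add atoms: chlorotriisopropylsilane, CC(C)[Si](Cl)(C(C)C)C(C)C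
Why: Imidazole-promoted silyl ether formation; the triisopropylsilyl group is chosen because it should survive amide bases, heat, the Lewis acid and aqueous RuO4 but fall to warm aqueous acid.

Step 2
Reactants: 2 (10-bromodecyloxy)triisopropylsilane
Product: 3 (10-iododecyloxy)triisopropylsilane
Conditions: NaI, acetone, reflux
Reagents that add atoms: sodium iodide, [Na+].[I-]
Why: Finkelstein halide exchange driven by precipitation of NaBr gives the iodide needed for fast trapping in step 3.

Step 3
Reactants: 3 (10-iododecyloxy)triisopropylsilane; 4 butadiene sulfone (3-sulfolene)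
Product: 6 2-[10-(triisopropylsilyloxy)decyl]-2,5-dihydrothiophene 1,1-dioxide (racemic), via 2-lithio-3-sulfolene 5 (not isolated)
Conditions: LiN(SiMe3)2 added dropwise to 3 + 4, THF–HMPA (4:1), −78 °C to −20 °C
Reagents that add atoms: none
Why: Alkylation of an α-sulfonyl carbanion, with the base added to the premixed partners so that the primary iodide traps the anion before it ring-opens; the new stereocentre is racemic and is erased in step 4.

Step 4
Reactants: 6 2-[10-(triisopropylsilyloxy)decyl]-2,5-dihydrothiophene 1,1-dioxide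
Product: 7 (E)-triisopropyl(tetradeca-11,13-dien-1-yloxy)silane
Conditions: xylene, BHT (trace), 130 °C, argon sweep
Reagents that add atoms: none
Why: Cheletropic (retro-[4+1]) extrusion of SO2 is suprafacial and disrotatory, and outward rotation of the single ring substituent should deliver the E diene.

Step 5
Reactants: 8 2,2-dimethyl-1,3-dioxan-5-one
Product: 10 2,2-dimethyl-4H-1,3-dioxin-5-yl acetate, via potassium enolate of the dioxanone 9 (not isolated)
Conditions: KN(SiMe3)2, THF, −78 °C; then Ac2O, −78 °C to 0 °C
Reagents that add atoms: acetic anhydride, CC(=O)OC(C)=O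
Why: Kinetic O-acylation of a potassium enolate (enol ester formation); the ketone is symmetrical, so only one enolate can form.

Step 6
Reactants: 10 2,2-dimethyl-4H-1,3-dioxin-5-yl acetate
Product: 11 2-acetoxyacrolein (3-oxoprop-1-en-2-yl acetate)
Conditions: toluene, 115 °C, acetone distilled off; solution used at once
Reagents that add atoms: none
Why: Retro-hetero-Diels–Alder reaction of the 4H-1,3-dioxin releases acetone and the 2-acyloxyacrolein under neutral conditions, which avoids polymerisation of the enal.

Step 7
Reactants: 7 (E)-triisopropyl(tetradeca-11,13-dien-1-yloxy)silane; 11 2-acetoxyacrolein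
Product: 12 (1S,2S)-1-formyl-2-[10-(triisopropylsilyloxy)decyl]cyclohex-3-en-1-yl acetate (formyl cis to the decyl chain)
Conditions: (3aR)-1-(2-methylphenyl)-3,3-diphenyltetrahydro-1H,3H-pyrrolo[1,2-c][1,3,2]oxazaborole (C24H24BNO, 20 mol %), (CF3SO2)2NH (18 mol %), CH2Cl2–toluene, −78 °C to −40 °C
Reagents that add atoms: none
Why: The oxazaborolidinium ion binds the formyl oxygen of 11 (B–O coordination reinforced by a formyl C–H···O contact), lowers the LUMO of the captodative alkene and triggers a concerted, asynchronous, normal-demand [4+2] cycloaddition in which the CH2–CH2 bond C5–C6 of the new ring (later C4–C3 of the lactone) leads and the hindered C1–C2 bond (later C2–C1') follows. The closest known reaction types are the oxazaborolidinium-catalysed enantioselective Diels–Alder reactions of 2-bromo- and 2-methylacrolein with acyclic dienes and the chiral-ammonium-catalysed enantioselective Diels–Alder reactions of 2-acyloxyacroleins. One ring is closed, the cyclohexene, in an intermolecular suprafacial–suprafacial [4+2] mode. C2 is controlled by the E geometry of 7 together with endo placement of the boron-bound formyl group (outside substituent and endo group end up cis), and the quaternary C1 is controlled by the catalyst aryl group, which covers one face of the s-trans enal so that the diene should add to the open Si face of the acetoxy-bearing carbon. The step needs ortho regioselectivity, which is secured because the largest HOMO coefficient sits at the unsubstituted diene terminus and meets the CH2 terminus of the formyl-activated alkene. It also needs endo selectivity, which is secured by secondary overlap of the activated C=O while the acetoxy group takes the exo site, and it needs tolerance of the silyl ether and the diene, which is secured by keeping (CF3SO2)2NH below the amount of oxazaborolidine so that no free acid is present; a minor exo isomer would be removed by chromatography.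

Step 8
Reactants: 12 (1S,2S)-1-formyl-2-[10-(triisopropylsilyloxy)decyl]cyclohex-3-en-1-yl acetate
Product: 13 (3S,4R)-3-acetoxy-14-(triisopropylsilyloxy)tetradecane-1,3,4-tricarboxylic acid
Conditions: RuCl3·xH2O (3 mol %), NaIO4 (6 equiv), MeCN–EtOAc–H2O, 0 °C to rt
Reagents that add atoms: sodium periodate, [Na+].[O-]I(=O)(=O)=O; water, O
Why: RuO4-catalysed oxidative cleavage turns the ring C=C into the two carboxyl groups and oxidises the formyl group in the same operation, while the acetate blocks periodate cleavage at the α-oxy carbonyl site and no bond to either stereocentre is broken.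

Step 9
Reactants: 13 (3S,4R)-3-acetoxy-14-(triisopropylsilyloxy)tetradecane-1,3,4-tricarboxylic acid
Product: 15 (2S)-2-[(1R)-1-carboxy-11-hydroxyundecyl]-5-oxooxolane-2-carboxylic acid, via trisodium seco-hydroxytricarboxylate 14 (not isolated)
Conditions: NaOH (2 M, 8 equiv), THF–H2O, 45 °C; then HCl (3 M) to pH 1, 45 °C
Reagents that add atoms: none
Why: Saponification of the acetate on the tricarboxylate (no α-proton is acidic enough for epimerisation or E1cB loss of the oxygen) is followed by acid desilylation and 5-exo-trig γ-lactonisation of the tertiary alcohol onto the propanoic acid arm, both stereocentres being retained.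

Step 10
Reactants: 16 D-malic acid ((R)-2-hydroxybutanedioic acid)
Product: 17 (R)-2-(trifluoroacetoxy)succinic anhydride ((3R)-2,5-dioxooxolan-3-yl trifluoroacetate)
Conditions: (CF3CO)2O (neat, 4 equiv), 0 °C to rt; volatiles removed in vacuo
Reagents that add atoms: trifluoroacetic anhydride, O=C(OC(=O)C(F)(F)F)C(F)(F)F
Why: O-acylation and mixed-anhydride cyclodehydration of a 1,4-diacid proceed without touching the stereocentre and mask the hydroxyl group for the coupling.

Step 11
Reactants: 15 (2S)-2-[(1R)-1-carboxy-11-hydroxyundecyl]-5-oxooxolane-2-carboxylic acid; 17 (R)-2-(trifluoroacetoxy)succinic anhydride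
Product: 19 (2S)-2-[(1R)-1-carboxy-11-{[(2R)-3-carboxy-2-hydroxypropanoyl]oxy}undecyl]-5-oxooxolane-2-carboxylic acid (target), via O-trifluoroacetyl ester 18 (not isolated)
Conditions: 17 (3 equiv), THF, rt; then H2O–THF, rt
Reagents that add atoms: none
Why: Regioselective alcoholysis of an unsymmetrical cyclic anhydride, in which the only alcohol of 15 attacks the carbonyl next to the electron-poor trifluoroacetoxy-bearing carbon (malate C1), after which water solvolyses the labile trifluoroacetate without touching the other esters or any stereocentre.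

**Compound list**
1 | 10-bromodecan-1-ol | OCCCCCCCCCCBr | starting material
2 | (10-bromodecyloxy)triisopropylsilane | CC(C)[Si](C(C)C)(C(C)C)OCCCCCCCCCCBr | intermediate
3 | (10-iododecyloxy)triisopropylsilane | CC(C)[Si](C(C)C)(C(C)C)OCCCCCCCCCCI | intermediate
4 | 3-sulfolene (2,5-dihydrothiophene 1,1-dioxide) | O=S1(=O)CC=CC1 | starting material
5 | 2-lithio-3-sulfolene | [Li+].O=S1(=O)CC=C[CH-]1 | intermediate
6 | 2-[10-(triisopropylsilyloxy)decyl]-2,5-dihydrothiophene 1,1-dioxide (racemic) | CC(C)[Si](C(C)C)(C(C)C)OCCCCCCCCCCC1C=CCS1(=O)=O | intermediate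
7 | (E)-triisopropyl(tetradeca-11,13-dien-1-yloxy)silane | CC(C)[Si](C(C)C)(C(C)C)OCCCCCCCCCC/C=C/C=C | intermediate
8 | 2,2-dimethyl-1,3-dioxan-5-one | CC1(C)OCC(=O)CO1 | starting material
9 | potassium 2,2-dimethyl-4H-1,3-dioxin-5-olate | [K+].CC1(C)OCC([O-])=CO1 | intermediate
10 | 2,2-dimethyl-4H-1,3-dioxin-5-yl acetate | CC(=O)OC1=COC(C)(C)OC1 | intermediate
11 | 2-acetoxyacrolein | C=C(OC(C)=O)C=O | intermediate
12 | (1S,2S)-1-formyl-2-[10-(triisopropylsilyloxy)decyl]cyclohex-3-en-1-yl acetate | CC(C)[Si](C(C)C)(C(C)C)OCCCCCCCCCC[C@H]1C=CCC[C@@]1(OC(C)=O)C=O | intermediate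
13 | (3S,4R)-3-acetoxy-14-(triisopropylsilyloxy)tetradecane-1,3,4-tricarboxylic acid | CC(C)[Si](C(C)C)(C(C)C)OCCCCCCCCCC[C@@H](C(=O)O)[C@](OC(C)=O)(C(=O)O)CCC(=O)O | intermediate
14 | trisodium (3S,4R)-3-hydroxy-14-(triisopropylsilyloxy)tetradecane-1,3,4-tricarboxylate | CC(C)[Si](C(C)C)(C(C)C)OCCCCCCCCCC[C@@H](C(=O)[O-])[C@](O)(C(=O)[O-])CCC(=O)[O-].[Na+].[Na+].[Na+] | intermediate
15 | (2S)-2-[(1R)-1-carboxy-11-hydroxyundecyl]-5-oxooxolane-2-carboxylic acid | OCCCCCCCCCC[C@@H](C(=O)O)[C@]1(C(=O)O)CCC(=O)O1 | intermediate
16 | D-malic acid | O=C(O)C[C@@H](O)C(=O)O | starting material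
17 | (R)-2-(trifluoroacetoxy)succinic anhydride | O=C1C[C@@H](OC(=O)C(F)(F)F)C(=O)O1 | intermediate
18 | O-trifluoroacetyl derivative of 19 | O=C(O)C[C@@H](OC(=O)C(F)(F)F)C(=O)OCCCCCCCCCC[C@@H](C(=O)O)[C@]1(C(=O)O)CCC(=O)O1 | intermediate
19 | (2S)-2-[(1R)-1-carboxy-11-{[(2R)-3-carboxy-2-hydroxypropanoyl]oxy}undecyl]-5-oxooxolane-2-carboxylic acid | O=C(O)C[C@@H](O)C(=O)OCCCCCCCCCC[C@@H](C(=O)O)[C@]1(C(=O)O)CCC(=O)O1 | target

**Step count**
Total step count: 11. Longest linear sequence: 8 (steps 1, 2, 3, 4, 7, 8, 9, 11).

**Steps most likely to fail**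

Step 7. The formyl and acetoxy groups may not be told apart well enough in the endo/exo sense. Facial selectivity may erode if an uncatalysed or acetoxy-bound pathway competes. The diene may also polymerise cationically before it cycloadds.

The fallback sets out from 7 and comes back at 15, and it sets the two stereocentres one after the other by known chemistry.
- Diels–Alder reaction of 7 with commercial 3-acryloyl-1,3-oxazolidin-2-one is run under {2,2'-(propane-2,2-diyl)bis[(4R)-4-tert-butyl-4,5-dihydro-1,3-oxazole]}Cu(SbF6)2 (10 mol %, CH2Cl2, rt). It should give the cis imide 3-({(1R,2S)-2-[10-(triisopropylsilyloxy)decyl]cyclohex-3-en-1-yl}carbonyl)-1,3-oxazolidin-2-one F1.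
- The same two C–C bonds are formed, and the decyl-bearing carbon is set by the catalyst and the endo rule. The minor trans isomer is removed by chromatography because it would lead to the antipodal enolate.
- Methanolysis (Mg(OMe)2, MeOH, 0 °C) gives methyl (1R,2S)-2-[10-(triisopropylsilyloxy)decyl]cyclohex-3-ene-1-carboxylate F2.
- Enolisation with KN(SiMe3)2 and oxidation with 2-(phenylsulfonyl)-3-phenyloxaziridine at −78 °C should place the hydroxyl group anti to the pseudoaxial decyl chain. The product is methyl (1S,2S)-1-hydroxy-2-[10-(triisopropylsilyloxy)decyl]cyclohex-3-ene-1-carboxylate F3.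
- RuCl3/NaIO4 cleavage as in step 8, with spontaneous lactonisation, gives (2R)-2-[(2S)-2-(methoxycarbonyl)-5-oxooxolan-2-yl]-12-(triisopropylsilyloxy)dodecanoic acid F4.
- NaOH followed by HCl, as in step 9, converts F4 into 15.

Step 11. The alcohol may attack the distal (C4) carbonyl of the anhydride. Acyl exchange with the two free carboxyl groups of 15 may also lead to oligomeric esters.

The fallback sets out from 15 and comes back at 19. It replaces acylation of the alcohol by O-alkylation of a carboxylate that has only one free acid.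
- 15 is converted with BnBr and KHCO3 in DMF into benzyl (2S)-2-[(1R)-1-(benzyloxycarbonyl)-11-hydroxyundecyl]-5-oxooxolane-2-carboxylate F5.
- An Appel-type iodination (I2, PPh3, imidazole, CH2Cl2) gives the corresponding primary iodide F6.
- Commercial D-aspartic acid 4-benzyl ester is diazotised (NaNO2, aqueous H2SO4, 0 °C, net retention) to (R)-4-(benzyloxy)-2-hydroxy-4-oxobutanoic acid F7.
- The preformed caesium salt of F7 displaces the iodide of F6 in DMF at rt to give the tribenzyl ester of the target F8.
- Hydrogenolysis (H2, Pd/C, EtOAc–EtOH) gives 19.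

Step 3. The sulfolenyl anion may ring-open to the dienylsulfinate, or it may be alkylated twice, before clean monoalkylation occurs.

The fallback sets out from 3 and comes back at 7, bypassing steps 3 and 4.
- Displacement of the iodide with lithium acetylide–ethylenediamine complex in DMSO gives (dodec-11-yn-1-yloxy)triisopropylsilane F9.
- Hydrozirconation with Cp2Zr(H)Cl followed by I2 gives (E)-(12-iodododec-11-en-1-yloxy)triisopropylsilane F10.
- Suzuki–Miyaura coupling with potassium vinyltrifluoroborate (PdCl2(dppf), Cs2CO3, THF–H2O) gives 7 with retention of the E geometry.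

**Further compounds**
F1 | step 7 | 3-({(1R,2S)-2-[10-(triisopropylsilyloxy)decyl]cyclohex-3-en-1-yl}carbonyl)-1,3-oxazolidin-2-one | CC(C)[Si](C(C)C)(C(C)C)OCCCCCCCCCC[C@H]1C=CCC[C@H]1C(=O)N2CCOC2=O
F2 | step 7 | methyl (1R,2S)-2-[10-(triisopropylsilyloxy)decyl]cyclohex-3-ene-1-carboxylate | CC(C)[Si](C(C)C)(C(C)C)OCCCCCCCCCC[C@H]1C=CCC[C@H]1C(=O)OC
F3 | step 7 | methyl (1S,2S)-1-hydroxy-2-[10-(triisopropylsilyloxy)decyl]cyclohex-3-ene-1-carboxylate | CC(C)[Si](C(C)C)(C(C)C)OCCCCCCCCCC[C@H]1C=CCC[C@@]1(O)C(=O)OC
F4 | step 7 | (2R)-2-[(2S)-2-(methoxycarbonyl)-5-oxooxolan-2-yl]-12-(triisopropylsilyloxy)dodecanoic acid | CC(C)[Si](C(C)C)(C(C)C)OCCCCCCCCCC[C@@H](C(=O)O)[C@]1(C(=O)OC)CCC(=O)O1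
F5 | step 11 | benzyl (2S)-2-[(1R)-1-(benzyloxycarbonyl)-11-hydroxyundecyl]-5-oxooxolane-2-carboxylate | OCCCCCCCCCC[C@@H](C(=O)OCc1ccccc1)[C@]1(C(=O)OCc2ccccc2)CCC(=O)O1
F6 | step 11 | benzyl (2S)-2-[(1R)-1-(benzyloxycarbonyl)-11-iodoundecyl]-5-oxooxolane-2-carboxylate | ICCCCCCCCCC[C@@H](C(=O)OCc1ccccc1)[C@]1(C(=O)OCc2ccccc2)CCC(=O)O1
F7 | step 11 | (R)-4-(benzyloxy)-2-hydroxy-4-oxobutanoic acid | O=C(OCc1ccccc1)C[C@@H](O)C(=O)O
F8 | step 11 | tribenzyl ester of 19 | O=C(OCc1ccccc1)C[C@@H](O)C(=O)OCCCCCCCCCC[C@@H](C(=O)OCc1ccccc1)[C@]1(C(=O)OCc2ccccc2)CCC(=O)O1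
F9 | step 3 | (dodec-11-yn-1-yloxy)triisopropylsilane | CC(C)[Si](C(C)C)(C(C)C)OCCCCCCCCCCC#C
F10 | step 3 | (E)-(12-iodododec-11-en-1-yloxy)triisopropylsilane | CC(C)[Si](C(C)C)(C(C)C)OCCCCCCCCCC/C=C/I
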